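Assumption: locants C1–C15 follow germacranolide numbering. C1 = THF CH–O, C4 = THF C(CH3)–O, C5=C6 = exocyclic enol-lactone alkene, C7=C11 = butenolide alkene, C8 = CH–O-acyl, C10 = C(OH)CH3, C12 = lactone C=O, C13 = CH2OAc, C2' = oxirane carbon of the ester. From the SMILES the target is 1S,4R,8S,10R,2'S. C4 and C7 are cis on C5=C6, which is E by CIP.

## Retrosynthetic overview
1. The last events are global desilylation and C13 acetylation. The 10-membered carbocycle is closed at C5=C6 by an intramolecular Horner–Wadsworth–Emmons (HWE) reaction of a C6-phosphonobutenolide with the C5 aldehyde.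
2. The phosphonobutenolide comes from a 2-silylfuran (singlet oxygen, then Pudovik addition and lactonisation). The C5 aldehyde comes from the vinyl group of linalool, and the C8 ester from (S)-2-methylglycidic acid.
3. The C8–C9 bond is made from a furyl-dithiane anion and a terminal C9/C10 epoxide. C8 is then set by CBS reduction.
4. The epoxide half comes from (R)-linalool (C4) by SeO2 oxidation, Sharpless epoxidation (C10, C1) and 5-exo cyclisation. The furan half comes from furan-3-ylmethanol, and the acid from methallyl alcohol.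
5. Ring order: THF, then the side-chain oxirane (brought in ready-made), then the butenolide (from the furan), then the 10-membered ring.

## Route

### THF–epoxide half (steps 1–5)

Step 1
Reactants: 1 (R)-(−)-linalool
Product: 2 (2E,6R)-2,6-dimethylocta-2,7-diene-1,6-diol
Conditions: SeO2 (0.3 equiv), t-BuOOH (2.5 equiv), salicylic acid (0.1 equiv), CH2Cl2, rt
Reagents that add atoms: tert-butyl hydroperoxide CC(C)(C)OO (oxygen relayed by catalytic SeO2, O=[Se]=O)
Why: Umbreit–Sharpless allylic oxidation (ene reaction, then [2,3]-shift) hydroxylates only the (E)-methyl group of the electron-rich trisubstituted alkene and leaves the chiral-pool centre (future C4, R) untouched.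

Step 2
Reactants: 2 (2E,6R)-2,6-dimethylocta-2,7-diene-1,6-diol
Product: 3 (3R)-5-[(2R,3R)-3-(hydroxymethyl)-3-methyloxiran-2-yl]-3-methylpent-1-en-3-ol
Conditions: Ti(OiPr)4 (0.15 equiv), D-(−)-DET (0.18 equiv), t-BuOOH (decane, 1.5 equiv), 4 Å MS, CH2Cl2, −25 °C
Reagents that add atoms: tert-butyl hydroperoxide CC(C)(C)OO
Why: In this Katsuki–Sharpless asymmetric epoxidation the primary (E)-allylic alcohol reacts far faster than the vinyl group of the tertiary carbinol, and D-(−)-DET gives the (2R,3R)-epoxide, which fixes C10 and, before inversion, C1.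

Step 3
Reactants: 3 epoxy diol
Product: 4 (2R)-2-[(2S,5R)-5-ethenyl-5-methyloxolan-2-yl]propane-1,2-diol (cis-2,5-THF)
Conditions: PPTS (10 mol %), CH2Cl2, 0 °C to rt
Reagents that add atoms: none
Why: The tertiary C4–OH opens the epoxide in a 5-exo-tet fashion at the epoxide CH, remote from the electron-withdrawing CH2OH, with inversion to give C1 = S; the C10–O bond is not broken, so C10 stays R.

Step 4
Reactants: 4 THF diol
Product: 5 (2R)-2-[(2S,5R)-5-ethenyl-5-methyloxolan-2-yl]-2-hydroxypropyl 4-methylbenzenesulfonate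
Conditions: TsCl (1.05 equiv), Et3N, Bu2SnO (2 mol %), CH2Cl2, 0 °C to rt
Reagents that add atoms: p-toluenesulfonyl chloride Cc1ccc(cc1)S(=O)(=O)Cl
Why: Stannylene-catalysed sulfonylation takes only the primary hydroxyl of the primary/tertiary 1,2-diol.

Step 5
Reactants: 5 primary tosylate
Product: 6 (2R,5S)-2-ethenyl-2-methyl-5-[(2R)-2-methyloxiran-2-yl]oxolane
Conditions: K2CO3, MeOH, rt
Reagents that add atoms: none
Why: Intramolecular Williamson (SN2) closure takes place at the primary carbon C9, so the C10–O bond and its configuration are retained.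

### Furan half (steps 6–10)

Step 6
Reactants: 7 furan-3-ylmethanol
Product: 8 tert-butyl(furan-3-ylmethoxy)dimethylsilane
Conditions: TBSCl, imidazole, DMF, rt
Reagents that add atoms: tert-butyldimethylsilyl chloride CC(C)(C)[Si](C)(C)Cl
Why: Standard O-silylation installs the silyl group that is moved onto carbon in the next step.

Step 7
Reactants: 8 furylmethyl TBS ether
Product: 10 [2-(tert-butyldimethylsilyl)furan-3-yl]methanol, via 2-lithiofuran 9 (not isolated)
Conditions: n-BuLi (1.2 equiv), HMPA (1.2 equiv), THF, −78 to 0 °C; then H2O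
Reagents that add atoms: none
Why: α-Lithiation next to the CH2OSi arm is followed by an intramolecular 1,4 O→C silyl migration (retro-Brook), which puts silicon regiospecifically on the carbon that becomes C12.

Step 8
Reactants: 10 2-silyl-3-(hydroxymethyl)furan
Product: 12 5-(tert-butyldimethylsilyl)-4-(hydroxymethyl)furan-3-carbaldehyde, via dilithiated furan 11 (not isolated)
Conditions: n-BuLi (2.2 equiv), DME, 0 °C; DMF, −78 °C to rt; then H2O
Reagents that add atoms: N,N-dimethylformamide CN(C)C=O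
Why: This is an alkoxide-directed ortho-lithiation; with C2 blocked by silicon, the CH2OLi group steers metalation to C4, and formylation brings in C8.

Step 9
Reactants: 12 furan aldehyde
Product: 13 [2-(tert-butyldimethylsilyl)-4-(1,3-dithian-2-yl)furan-3-yl]methanol
Conditions: HS(CH2)3SH (1.1 equiv), MgBr2·OEt2 (cat.), Et2O, rt
Reagents that add atoms: propane-1,3-dithiol SCCCS
Why: Mild Lewis-acid thioacetalisation converts the aldehyde into an acyl-anion precursor without protodesilylating the furan.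

Step 10
Reactants: 13 dithianyl furylmethanol
Product: 14 2-[5-(tert-butyldimethylsilyl)-4-(tert-butyldimethylsilyloxymethyl)furan-3-yl]-1,3-dithiane
Conditions: TBSCl, imidazole, DMF, rt
Reagents that add atoms: tert-butyldimethylsilyl chloride CC(C)(C)[Si](C)(C)Cl
Why: O-Silylation masks C13–OH as a poor leaving group that survives organolithium, oxidation and olefination conditions.

### Side-chain acid (steps 11–13)

Step 11
Reactants: 15 2-methylprop-2-en-1-ol
Product: 17 [(2S)-2-methyloxiran-2-yl]methyl 4-nitrobenzoate, via (R)-2-methylglycidol 16 (not isolated)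
Conditions: Ti(OiPr)4 (5 mol %), D-(−)-DIPT (6 mol %), cumene hydroperoxide, 4 Å MS, CH2Cl2, −20 °C; P(OMe)3; then Et3N, 4-nitrobenzoyl chloride, 0 °C; recrystallise
Reagents that add atoms: cumene hydroperoxide CC(C)(OO)c1ccccc1; 4-nitrobenzoyl chloride O=C(Cl)c1ccc(cc1)[N+](=O)[O-]
Why: Catalytic Sharpless epoxidation with the D-(−)-tartrate sets C2', and in-situ acylation turns the water-soluble glycidol into a crystalline ester whose ee is raised by recrystallisation.

Step 12
Reactants: 17 glycidyl 4-nitrobenzoate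
Product: 16 [(2R)-2-methyloxiran-2-yl]methanol
Conditions: K2CO3 (cat.), MeOH, 0 °C; filter, distil
Reagents that add atoms: none
Why: Base-catalysed transesterification frees the alcohol, and the degenerate Payne rearrangement of this glycidol returns the same enantiomer, so no ee is lost.

Step 13
Reactants: 16 (R)-2-methylglycidol
Product: 18 (2S)-2-methyloxirane-2-carboxylic acid
Conditions: RuCl3·xH2O (2 mol %), NaIO4 (3 equiv), MeCN/EtOAc/H2O, 0 °C to rt
Reagents that add atoms: water O (the new oxygen enters through the aldehyde hydrate)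
Why: Sharpless RuO4 oxidation takes epoxy alcohols to glycidic acids without touching the quaternary stereocentre; the descriptor changes from R to S only because the CIP ranks change.

### Fragment union and ring closure (steps 14–23)

Step 14
Reactants: 14 furyl dithiane; 6 terminal epoxide
Product: 21 2-{(2R)-2-[(2S,5R)-5-ethenyl-5-methyloxolan-2-yl]-2-(triethylsilyloxy)propyl}-2-[5-(tert-butyldimethylsilyl)-4-(tert-butyldimethylsilyloxymethyl)furan-3-yl]-1,3-dithiane, via lithiated dithiane 19 (not isolated), via lithium alkoxide 20 (not isolated)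
Conditions: 14, n-BuLi (1.05 equiv), THF/HMPA 10:1, −78 to −30 °C; 6, −30 °C to rt; then TESCl, 0 °C
Reagents that add atoms: chlorotriethylsilane CC[Si](Cl)(CC)CC
Why: The Corey–Seebach acyl anion opens the epoxide by SN2 at the unsubstituted C9, so C10 is retained; HMPA keeps the O-silyl/carbanion side of the Brook equilibrium favoured, and the tertiary alkoxide is capped in the same flask.

Step 15
Reactants: 21 coupled dithiane
Product: 22 (3R)-1-[5-(tert-butyldimethylsilyl)-4-(tert-butyldimethylsilyloxymethyl)furan-3-yl]-3-[(2S,5R)-5-ethenyl-5-methyloxolan-2-yl]-3-(triethylsilyloxy)butan-1-one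
Conditions: MeI (excess), CaCO3, MeCN/H2O 9:1, 45 °C
Reagents that add atoms: water O
Why: Alkylative dithiane hydrolysis is non-oxidative and buffered, so furan, vinyl group and silyl ethers survive and the β-silyloxy ketone does not eliminate.

Step 16
Reactants: 22 furyl ketone
Product: 23 (1S,3R)-1-[5-(tert-butyldimethylsilyl)-4-(tert-butyldimethylsilyloxymethyl)furan-3-yl]-3-[(2S,5R)-5-ethenyl-5-methyloxolan-2-yl]-3-(triethylsilyloxy)butan-1-ol
Conditions: (R)-Me-CBS (0.3 equiv), catecholborane (2 equiv), toluene, −40 to −20 °C; MeOH, then aq NaOH work-up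
Reagents that add atoms: none
Why: In this Corey–Bakshi–Shibata reduction the ortho-substituted furyl group acts as the large substituent and CH2R as the small one, so the (R)-catalyst gives the (S)-carbinol (C8), as with acetophenone; catecholborane does not hydroborate the vinyl group.

Step 17
Reactants: 18 (S)-2-methylglycidic acid; 23 (8S)-alcohol
Product: 25 (1S,3R)-1-[5-(tert-butyldimethylsilyl)-4-(tert-butyldimethylsilyloxymethyl)furan-3-yl]-3-[(2S,5R)-5-ethenyl-5-methyloxolan-2-yl]-3-(triethylsilyloxy)butyl (2S)-2-methyloxirane-2-carboxylate, via mixed anhydride 24 (not isolated)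
Conditions: 18, 2,4,6-trichlorobenzoyl chloride, Et3N, THF, 0 °C; then 23, DMAP, toluene, rt
Reagents that add atoms: none
Why: Yamaguchi esterification couples the α-quaternary acid to the hindered secondary alcohol with retention at C8 and C2', and acylating C8–OH now prevents 8,12-translactonisation once the butenolide exists.

Step 18
Reactants: 25 silylfuran ester
Product: 27 (1S,3R)-1-[4-(tert-butyldimethylsilyloxymethyl)-2-hydroxy-5-oxo-2,5-dihydrofuran-3-yl]-3-[(2S,5R)-5-ethenyl-5-methyloxolan-2-yl]-3-(triethylsilyloxy)butyl (2S)-2-methyloxirane-2-carboxylate (C6 lactol epimers), via furan endoperoxide 26 (not isolated)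
Conditions: O2, hν (visible), rose bengal (cat.), THF, −78 °C; then H2O, to 0 °C
Reagents that add atoms: dioxygen O=O
Why: [4+2] photooxygenation of the 2-silylfuran is followed by silyl migration, which makes the silicon-bearing carbon the lactone carbonyl C12 regiospecifically; the vinyl group has no allylic hydrogen and is inert to singlet oxygen.

Step 19
Reactants: 27 γ-hydroxybutenolide
Product: 29 (1S,3R)-1-[4-(tert-butyldimethylsilyloxymethyl)-2-(diethoxyphosphoryl)-5-oxo-2,5-dihydrofuran-3-yl]-3-[(2S,5R)-5-ethenyl-5-methyloxolan-2-yl]-3-(triethylsilyloxy)butyl (2S)-2-methyloxirane-2-carboxylate (C6 epimers), via open-chain hydroxyphosphonate acid 28 (not isolated)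
Conditions: HP(O)(OEt)2 (3 equiv), Et3N (1.5 equiv), CH2Cl2, 0 °C to rt; then 10 % aq citric acid, concentrate
Reagents that add atoms: diethyl phosphite CCOP(=O)OCC
Why: Pudovik addition to the ring-opened (Z)-4-oxo-enoate is followed by spontaneous lactonisation of the cis γ-hydroxy acid, the same way phthalide-3-phosphonates are made from 2-formylbenzoic acid.

Step 20
Reactants: 29 phosphonobutenolide
Product: 30 (1S,3R)-1-[4-(tert-butyldimethylsilyloxymethyl)-2-(diethoxyphosphoryl)-5-oxo-2,5-dihydrofuran-3-yl]-3-[(2S,5R)-5-formyl-5-methyloxolan-2-yl]-3-(triethylsilyloxy)butyl (2S)-2-methyloxirane-2-carboxylate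
Conditions: O3, CH2Cl2, Sudan III indicator, −78 °C; then Me2S
Reagents that add atoms: ozone [O-][O+]=O
Why: Ozonolysis cleaves the isolated monosubstituted alkene much faster than the tetrasubstituted, electron-poor butenolide alkene and gives a non-enolisable C5 aldehyde on the quaternary C4.

Step 21
Reactants: 30 seco phosphonate aldehyde
Product: 31 10-O-triethylsilyl-13-O-tert-butyldimethylsilyl-13-deacetyl target (10-membered ring closed, C5=C6 E)
Conditions: slow addition (12 h) of 30 to LiCl (20 equiv), i-Pr2NEt (5 equiv), MeCN, final 1 mM, 25–40 °C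
Reagents that add atoms: none
Why: This Masamune–Roush intramolecular HWE macrocyclisation is irreversible through phosphate loss and pre-organised by the cis-2,5-THF and the two quaternary carbons, and the nine-membered oxa-bridged ring accepts only the alkene with C4 and C7 cis, the required (E)-enol lactone.

Step 22
Reactants: 31 bis-silyl macrocycle
Product: 32 13-deacetyl target (C10 and C13 free hydroxyls)
Conditions: Et3N·3HF (excess), THF, rt
Reagents that add atoms: none
Why: Near-neutral fluoride desilylation removes the primary TBS and tertiary TES ethers together and at room temperature does not open the electron-poor glycidic ester epoxide.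

Step 23
Reactants: 32 C10,C13-diol
Product: 33 CNP0142137.1 (target)
Conditions: Ac2O (1.5 equiv), pyridine, CH2Cl2, 0 °C
Reagents that add atoms: acetic anhydride CC(=O)OC(C)=O
Why: Acetylation without DMAP takes the primary allylic C13–OH and leaves the hindered tertiary C10–OH free.

## Compound list
1 | (R)-(−)-linalool | C=C[C@](C)(O)CCC=C(C)C | starting material
2 | (2E,6R)-2,6-dimethylocta-2,7-diene-1,6-diol | C=C[C@](C)(O)CC/C=C(\C)CO | intermediate
3 | (3R)-5-[(2R,3R)-3-(hydroxymethyl)-3-methyloxiran-2-yl]-3-methylpent-1-en-3-ol | C=C[C@](C)(O)CC[C@H]1O[C@]1(C)CO | intermediate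
4 | (2R)-2-[(2S,5R)-5-ethenyl-5-methyloxolan-2-yl]propane-1,2-diol | C=C[C@@]1(C)CC[C@H](O1)[C@](C)(O)CO | intermediate
5 | primary tosylate of 4 | C=C[C@@]1(C)CC[C@H](O1)[C@](C)(O)COS(=O)(=O)c2ccc(C)cc2 | intermediate
6 | (2R,5S)-2-ethenyl-2-methyl-5-[(2R)-2-methyloxiran-2-yl]oxolane | C=C[C@@]1(C)CC[C@H](O1)[C@@]2(C)CO2 | intermediate
7 | furan-3-ylmethanol | OCc1ccoc1 | starting material
8 | tert-butyl(furan-3-ylmethoxy)dimethylsilane | CC(C)(C)[Si](C)(C)OCc1ccoc1 | intermediate
9 | 2-lithio derivative of 8 | [Li]c1occc1CO[Si](C)(C)C(C)(C)C | intermediate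
10 | [2-(tert-butyldimethylsilyl)furan-3-yl]methanol | OCc1ccoc1[Si](C)(C)C(C)(C)C | intermediate
11 | C4,O-dilithio derivative of 10 | [Li]OCc1c([Li])coc1[Si](C)(C)C(C)(C)C | intermediate
12 | 5-(tert-butyldimethylsilyl)-4-(hydroxymethyl)furan-3-carbaldehyde | O=Cc1coc([Si](C)(C)C(C)(C)C)c1CO | intermediate
13 | [2-(tert-butyldimethylsilyl)-4-(1,3-dithian-2-yl)furan-3-yl]methanol | OCc1c(C2SCCCS2)coc1[Si](C)(C)C(C)(C)C | intermediate
14 | TBS ether of 13 | CC(C)(C)[Si](C)(C)OCc1c(C2SCCCS2)coc1[Si](C)(C)C(C)(C)C | intermediate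
15 | 2-methylprop-2-en-1-ol | C=C(C)CO | starting material
16 | [(2R)-2-methyloxiran-2-yl]methanol | OC[C@]1(C)CO1 | intermediate
17 | [(2S)-2-methyloxiran-2-yl]methyl 4-nitrobenzoate | O=C(OC[C@]1(C)CO1)c2ccc(cc2)[N+](=O)[O-] | intermediate
18 | (2S)-2-methyloxirane-2-carboxylic acid | OC(=O)[C@]1(C)CO1 | intermediate
19 | 2-lithio-1,3-dithiane derived from 14 | CC(C)(C)[Si](C)(C)OCc1c(C2([Li])SCCCS2)coc1[Si](C)(C)C(C)(C)C | intermediate
20 | lithium C10-alkoxide from epoxide opening | C=C[C@@]1(C)CC[C@H](O1)[C@](C)(O[Li])CC2(SCCCS2)c3coc([Si](C)(C)C(C)(C)C)c3CO[Si](C)(C)C(C)(C)C | intermediate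
21 | coupled C8 dithiane, C10-OTES | C=C[C@@]1(C)CC[C@H](O1)[C@](C)(O[Si](CC)(CC)CC)CC2(SCCCS2)c3coc([Si](C)(C)C(C)(C)C)c3CO[Si](C)(C)C(C)(C)C | intermediate
22 | C8 furyl ketone | C=C[C@@]1(C)CC[C@H](O1)[C@](C)(O[Si](CC)(CC)CC)CC(=O)c2coc([Si](C)(C)C(C)(C)C)c2CO[Si](C)(C)C(C)(C)C | intermediate
23 | (8S)-furyl carbinol | C=C[C@@]1(C)CC[C@H](O1)[C@](C)(O[Si](CC)(CC)CC)C[C@H](O)c2coc([Si](C)(C)C(C)(C)C)c2CO[Si](C)(C)C(C)(C)C | intermediate
24 | (2S)-2-methyloxirane-2-carboxylic 2,4,6-trichlorobenzoic anhydride | O=C(OC(=O)[C@]1(C)CO1)c2c(Cl)cc(Cl)cc2Cl | intermediate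
25 | C8 (2S)-2-methylglycidate of 23 | C=C[C@@]1(C)CC[C@H](O1)[C@](C)(O[Si](CC)(CC)CC)C[C@H](OC(=O)[C@]3(C)CO3)c2coc([Si](C)(C)C(C)(C)C)c2CO[Si](C)(C)C(C)(C)C | intermediate
26 | C6,C12-endoperoxide of furan 25 | C=C[C@@]1(C)CC[C@H](O1)[C@](C)(O[Si](CC)(CC)CC)C[C@H](OC(=O)[C@]3(C)CO3)C2=C(CO[Si](C)(C)C(C)(C)C)C4([Si](C)(C)C(C)(C)C)OOC2O4 | intermediate
27 | γ-hydroxybutenolide (C6 epimers) | C=C[C@@]1(C)CC[C@H](O1)[C@](C)(O[Si](CC)(CC)CC)C[C@H](OC(=O)[C@]3(C)CO3)C2=C(CO[Si](C)(C)C(C)(C)C)C(=O)OC2O | intermediate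
28 | open-chain (Z)-γ-hydroxy-γ-phosphono enoic acid | C=C[C@@]1(C)CC[C@H](O1)[C@](C)(O[Si](CC)(CC)CC)C[C@H](OC(=O)[C@]3(C)CO3)/C(C(O)P(=O)(OCC)OCC)=C(\CO[Si](C)(C)C(C)(C)C)C(=O)O | intermediate
29 | C6-(diethoxyphosphoryl)butenolide (C6 epimers) | C=C[C@@]1(C)CC[C@H](O1)[C@](C)(O[Si](CC)(CC)CC)C[C@H](OC(=O)[C@]3(C)CO3)C2=C(CO[Si](C)(C)C(C)(C)C)C(=O)OC2P(=O)(OCC)OCC | intermediate
30 | seco C5 aldehyde / C6 phosphonate | O=C[C@@]1(C)CC[C@H](O1)[C@](C)(O[Si](CC)(CC)CC)C[C@H](OC(=O)[C@]3(C)CO3)C2=C(CO[Si](C)(C)C(C)(C)C)C(=O)OC2P(=O)(OCC)OCC | intermediate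
31 | macrocycle, 10-OTES, 13-OTBS | CC(C)(C)[Si](C)(C)OCC1=C2/C(=C\[C@@]3(C)CC[C@H](O3)[C@](C)(O[Si](CC)(CC)CC)C[C@@H]2OC(=O)[C@]2(C)CO2)OC1=O | intermediate
32 | 13-deacetyl target | OCC1=C2/C(=C\[C@@]3(C)CC[C@H](O3)[C@](C)(O)C[C@@H]2OC(=O)[C@]2(C)CO2)OC1=O | intermediate
33 | CNP0142137.1 | CC(=O)OCC1=C2/C(=C\[C@@]3(C)CC[C@H](O3)[C@](C)(O)C[C@@H]2OC(=O)[C@]2(C)CO2)OC1=O | target

## Step count
- Total step count: 23.
- Longest linear sequence: 15 (steps 1–5 or steps 6–10, then 14–23). 15/23 = 0.65.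
- The acid branch (steps 11–13) joins at step 17.

## Steps most likely to fail

**Step 21 (HWE macrocyclisation).** The olefination must pass through a congested adduct between a fully substituted C6 and a neopentyl aldehyde, and oligomers may win.
- The fallback closes the same bond by an addition/elimination sequence instead of an olefination. It sets out from 27.
- NaBH4 (EtOH, 0 °C, acidic work-up) gives the C6H2 butenolide F9.
- Ozonolysis gives the butenolide aldehyde F10.
- TBSOTf/Et3N (0 °C, brief) gives the 2-silyloxyfuran aldehyde F11.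
- BF3·OEt2 at −78 °C under high dilution effects a vinylogous Mukaiyama aldol ring closure to the macrocyclic aldol F12. Its C5/C6 epimers do not matter.
- MsCl/Et3N gives the C5 mesylate F13. With DBU this undergoes E1cB loss of mesylate, which leaves far better than the C13 silyloxy group.
- The fallback comes back to the route at 31.

**Step 14 (dithiane/epoxide coupling).** The hindered, aryl-stabilised anion 19 may be too sluggish toward the neopentyl-type epoxide carbon.
- The fallback reverses the roles: C8 is carried by the THF half and the furan becomes the C7 nucleophile.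
- Setting out from 6, the small 2-lithio-1,3-dithiane opens the epoxide to the dithianyl carbinol F1.
- TESOTf/2,6-lutidine gives the silyl ether F2, and MeI/CaCO3 gives the C8 aldehyde F3.
- Setting out from 10, the dianion 11 is quenched with I2 to give the 4-iodofuran carbinol F4, and TBSCl/imidazole gives the iodofuran silyl ether F5.
- t-BuLi (Et2O, −78 °C) gives the 4-lithiofuran F6, which adds to F3 to give the C8 carbinol mixture F7.
- Dess–Martin oxidation comes back to the route at 22.

**Step 16 (CBS reduction).** The bulky β-quaternary alkyl arm may erode the large/small discrimination.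
- The fallback gives up reagent control for a stereoconvergent sequence. It sets out from 22.
- NaBH4/MeOH gives 23 together with the (8R)-carbinol F8, and the two diastereomers are separated on silica.
- 23 goes through step 17.
- F8 is esterified with acid 18 under Mitsunobu conditions (PPh3, DIAD, toluene, 0 °C) with inversion at C8.
- Both epimers therefore come back to the route at 25.

## Further compounds
F1 | step 14 | (2R)-1-(1,3-dithian-2-yl)-2-[(2S,5R)-5-ethenyl-5-methyloxolan-2-yl]propan-2-ol | C=C[C@@]1(C)CC[C@H](O1)[C@](C)(O)CC2SCCCS2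
F2 | step 14 | triethylsilyl ether of F1 | C=C[C@@]1(C)CC[C@H](O1)[C@](C)(O[Si](CC)(CC)CC)CC2SCCCS2
F3 | step 14 | (3R)-3-[(2S,5R)-5-ethenyl-5-methyloxolan-2-yl]-3-(triethylsilyloxy)butanal | C=C[C@@]1(C)CC[C@H](O1)[C@](C)(O[Si](CC)(CC)CC)CC=O
F4 | step 14 | [2-(tert-butyldimethylsilyl)-4-iodofuran-3-yl]methanol | OCc1c(I)coc1[Si](C)(C)C(C)(C)C
F5 | step 14 | TBS ether of F4 | CC(C)(C)[Si](C)(C)OCc1c(I)coc1[Si](C)(C)C(C)(C)C
F6 | step 14 | 4-lithiofuran from F5 | CC(C)(C)[Si](C)(C)OCc1c([Li])coc1[Si](C)(C)C(C)(C)C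
F7 | step 14 | C8 carbinol, both C8 epimers | C=C[C@@]1(C)CC[C@H](O1)[C@](C)(O[Si](CC)(CC)CC)CC(O)c2coc([Si](C)(C)C(C)(C)C)c2CO[Si](C)(C)C(C)(C)C
F8 | step 16 | (8R)-epimer of 23 | C=C[C@@]1(C)CC[C@H](O1)[C@](C)(O[Si](CC)(CC)CC)C[C@@H](O)c2coc([Si](C)(C)C(C)(C)C)c2CO[Si](C)(C)C(C)(C)C
F9 | step 21 | C6H2 butenolide with vinyl group | C=C[C@@]1(C)CC[C@H](O1)[C@](C)(O[Si](CC)(CC)CC)C[C@H](OC(=O)[C@]3(C)CO3)C2=C(CO[Si](C)(C)C(C)(C)C)C(=O)OC2
F10 | step 21 | C6H2 butenolide C5 aldehyde | O=C[C@@]1(C)CC[C@H](O1)[C@](C)(O[Si](CC)(CC)CC)C[C@H](OC(=O)[C@]3(C)CO3)C2=C(CO[Si](C)(C)C(C)(C)C)C(=O)OC2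
F11 | step 21 | 2-(tert-butyldimethylsilyloxy)furan C5 aldehyde | O=C[C@@]1(C)CC[C@H](O1)[C@](C)(O[Si](CC)(CC)CC)C[C@H](OC(=O)[C@]3(C)CO3)c2coc(O[Si](C)(C)C(C)(C)C)c2CO[Si](C)(C)C(C)(C)C
F12 | step 21 | macrocyclic C5-hydroxy aldol (C5/C6 epimers) | CC(C)(C)[Si](C)(C)OCC1=C2C(C(O)[C@@]3(C)CC[C@H](O3)[C@](C)(O[Si](CC)(CC)CC)C[C@@H]2OC(=O)[C@]2(C)CO2)OC1=O
F13 | step 21 | C5 mesylate of F12 | CC(C)(C)[Si](C)(C)OCC1=C2C(C(OS(C)(=O)=O)[C@@]3(C)CC[C@H](O3)[C@](C)(O[Si](CC)(CC)CC)C[C@@H]2OC(=O)[C@]2(C)CO2)OC1=O
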